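## Structural features

The target is a single cyclohexene ring whose only alkene is C2=C3; the two phenyl rings belong to benzoate esters on the allylic oxygens at C1 and C4, and C6 carries the one-carbon branch C7 (numbering: C1 = CH(OBz) next to the quaternary C6, C4 = CH(OBz), C5 = CH(OH), C6 = C(OH), C7 = CH2OH). Four stereocentres form an unbroken chain C4–C5–C6–C1, with C6 quaternary (tertiary hydroxyl plus hydroxymethyl); the configuration is 1S,4R,5S,6R. In relative terms the two benzoyloxy groups are cis to each other, the C5 hydroxyl is trans to both of its oxygenated neighbours (C4 and C6), and the C6 hydroxyl is cis to the C1 benzoate. Five oxygens sit on C1, C4, C5, C6 and C7; two are acylated and three are free, so each ester has a free hydroxyl in a 1,2- or 1,3-relationship. The fragile points are therefore benzoyl migration (especially toward the primary O7) and ester cleavage under base, ionisation or allylic transposition of the two allylic esters under strong acid or heat, and dehydration toward an arene. The real difficulty is not the carbon skeleton but telling five oxygens apart while setting a trans-5,6-diol next to a cis-1,4-diester at a quaternary centre. The key step exploits the fact that this oxygen pattern is a hydroxymethyl-para-benzoquinone in disguise: C1 and C4 are the carbonyl carbons, C2=C3 is the unsubstituted alkene that can be hidden in a cyclopentadiene adduct, and the substituted C5=C6 ene-dione alkene is then the only electron-poor alkene, with one face closed by the norbornene unit.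

## Logic of the disconnections

13 to 12: the O7–Si bond is cut. The primary hydroxyl is the most nucleophilic oxygen and the natural resting place of a migrating benzoyl group, so it stays capped until the very end. No skeletal simplification results, but every earlier step has one oxygen fewer to distinguish. The forward step must remove silicon without base, so that two benzoates next to three hydroxyls stay where they are.

12 to 10: the C6–OH bond is cut and C6 is reconnected to O5 as an oxirane. A trans-diol with one tertiary carbinol is the hydrolysis product of a trisubstituted epoxide opened at its tertiary carbon, and in 10 the C1 ester stands anti to the oxirane and can assist. The gain is that in 10 all five oxygens differ in kind (two esters, one oxirane, one silyl ether), so 10 can be made by plain exhaustive acylation. The forward step must open at C6 and not at C5, with inversion, and leave the acyl group on O1.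

10 to 9: the two acyl–oxygen bonds at O1 and O4 are cut. In 9 these are the only free hydroxyls, so no selectivity is asked of the acylation. The forward step must acylate a hindered secondary hydroxyl next to the quaternary carbon without base-induced epoxide migration.

9 to 8 (and 4): in the retrosynthetic sense 4 is added across C2=C3, forming two C–C bonds to C2 and C3. This masks the alkene and turns the flat ring into a folded tricycle with two distinct faces. The forward cycloreversion must be run hot enough to expel 4 yet spare an epoxide and two free hydroxyls.

8 to 7: the C1–H and C4–H bonds are cut, returning both carbinols to ketones. The cis-1,4-diol anti to the oxirane corresponds to double hydride delivery from the open convex face. Two stereocentres disappear. The forward reduction must attack both ketones from the convex face and leave the α,β-epoxy ketone units otherwise intact.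

7 to 5: the C5–O and C6–O bonds of the oxirane are cut (key disconnection). One ring and two stereocentres are removed, and an ene-dione alkene is restored. The forward step needs a nucleophilic oxidant that attacks only this alkene, only from the convex face, and faster than base can enolise the ene-dione.

5 to 3 and 4: the two C–C bonds from C2 and C3 to the five-membered ring are cut. Four stereocentres and the whole scaffold vanish, leaving an achiral quinone and a symmetric diene. The forward cycloaddition must choose the unsubstituted alkene, the endo topology, and one enantiotopic face, which requires the catalyst to tell the two carbonyl groups of 3 apart.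

3 to 2: the two carbonyl oxygens are traced back to aryl methyl ethers. This exchanges a reactive quinone for a shelf-stable arene. The oxidant must spare the silyl ether.

2 to 1: the O–Si bond is cut, giving a commercial benzylic alcohol with a single hydroxyl, so silylation is unambiguous.

## Other disconnections considered

Alternative 1: The cut goes through C4–C5 and C6–C1, so the ring is assembled from the four-carbon diene A1, (1E,3E)-buta-1,3-diene-1,4-diyl diacetate (C1–C4), and the two-carbon dienophile A2, (2E)-2,3-bis(chloroacetoxy)prop-2-enal (C5, C6, C7).
- Forward key step: a catalysed [4+2] cycloaddition (chiral oxazaborolidinium or chiral primary ammonium salt) would give cycloadduct A3 with all four ring stereocentres at once. The cis-1,4 pattern comes from the E,E diene, the trans-5,6 pattern from the E dienophile, and the C1/C6 relationship from a transition state with the C6 acyloxy group endo and the formyl group exo.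
- In its favour: maximal convergence, no scaffold to put on and take off, every oxygen already in place, and only the aldehyde to reduce.
- Against it here: A1 is substituted at both termini and only weakly activated; A2 is a trisubstituted enal whose β-acyloxy group lowers its reactivity and can be lost or isomerised once the carbonyl is activated; four selectivities (endo/exo, face, and two alkene geometries that must survive) have to hold simultaneously on a substrate pair without close precedent. The C1/C4 acetates of A3 are also not the benzoates required, so an ester exchange next to the C5/C6 chloroacetates, or a differently acylated diene, would be needed, and reduction of the aldehyde next to a tertiary ester invites acyl migration to O7.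
- Comparison: on step economy this plan is clearly better (roughly half the steps). On the regiochemical question it is equal (both use a symmetric diene). On mechanism it is weaker, because its stereocontrol rests on a flexible bimolecular transition state whereas the chosen plan reads its C5/C6 and C1/C4 stereochemistry from a rigid scaffold with well-established facial bias.

Alternative 2: The cut removes the C1–O and C4–O bonds.
- Forward key step: diene A4, a 5,6-trans-dioxygenated cyclohexa-1,3-diene in which a di-tert-butylsilylene ties O5 to O7 and the tertiary O6 hydroxyl is free, would take up singlet oxygen across C1 and C4 to give endoperoxide A5. Reduction of the O–O bond, dibenzoylation of the two secondary allylic hydroxyls and removal of the silylene would finish the synthesis.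
- In its favour: both allylic C–O bonds are made in one step and are cis by construction; the C2=C3 alkene appears in the right place in the same step; after O–O cleavage only O1 and O4 are acylable (O6 is tertiary, O5 and O7 are tied up), which is as clean as the chosen plan; and no epoxide opening is needed, so the regiochemical risk of step 8 does not exist. On these points the alternative is the equal or the better.
- Against it here: the difficulty is moved into A4. An enantiopure trans-diol diene with a quaternary carbinol has no short preparation and is one dehydration away from an arene. The peroxide must add syn to the tertiary hydroxyl and anti to O5, which is plausible but rests on a modest bias. The endoperoxide is also base-sensitive (Kornblum–DeLaMare fragmentation), so it must be reduced before any acylation.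
- Comparison: the endgame after the key step is shorter than in the chosen plan, but the total count would be higher because of A4. Facial control from two ring substituents is less secure than control by the norbornene fold.

Alternative 3: The cut removes the C1–O and C6–O bonds.
- Forward key step: chirality would come from A6, (1S,2S)-3-bromocyclohexa-3,5-diene-1,2-diol obtained by microbial arene oxidation. Inversion of its remote hydroxyl with benzoic acid (Mitsunobu reaction), silylation of the other hydroxyl and replacement of bromine by a silyloxymethyl group would give diene A7. OsO4 with N-methylmorpholine N-oxide should then dihydroxylate the trisubstituted C6=C1 bond anti to the C5 silyloxy group to give diol A8; benzoylation of the secondary C1 hydroxyl and desilylation would complete the target.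
- In its favour: the absolute configuration comes from an enzymatic oxidation and is essentially secure, which is better than the chosen plan's reliance on a catalyst distinguishing two similar carbonyls. The cis C1/C6 diol is made directly by a suprafacial reaction, so no epoxide opening is needed, and the last benzoylation only has to distinguish a secondary from a tertiary hydroxyl.
- Against it here: the osmylation must pick one alkene of a conjugated diene (the more electron-rich but more hindered C6=C1 over C2=C3) and stop at the diol. The Mitsunobu inversion of a dienylic alcohol competes with allylic transposition and aromatisation. The two hydroxyls of A6 must be differentiated in the less natural sense (the one nearer bromine silylated), which costs steps.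
- Comparison: step count would be about equal to the chosen plan. The alternative is better on absolute stereocontrol and on avoiding the epoxide opening. The chosen plan is better on site selectivity of the oxidation, because the competing alkene is not present when the oxidant is used.

Key step: step 4

**Remarks and assumptions**

- Atom labels C1–C7 of the target are used for all intermediates in the reasoning; systematic names of the tricyclic compounds carry their own locants.
- Stereochemical consistency: 5 is the endo adduct (ring-fusion hydrogens on the convex face), 7 carries the oxirane oxygen cis to those hydrogens, and relay through steps 5–8 leads to 1S,4R,5S,6R in 13.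
- Protecting group: the silyl group is tert-butyldiphenylsilyl rather than a smaller trialkylsilyl group. It must survive the acidic oxidant of step 2 and the aqueous acid of step 8 and keep O7 blocked while a benzoyl group sits next to it; the skeleton and the bonds formed in the key step are unaffected.
- Starting material: the hydroquinone dimethyl ether is used because a free hydroquinone would compete with the primary alcohol in the silylation.
- Catalyst antipode in step 3: the (R)-catalyst is chosen from the accepted transition-state picture (binding at the C4 carbonyl, diene on the unscreened face). If the adduct proved antipodal, the (S)-catalyst would be used and nothing else changes.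

## Route

Step 1
Reactants: 1 (2,5-dimethoxyphenyl)methanol
Product: 2 tert-butyl[(2,5-dimethoxyphenyl)methoxy]diphenylsilane
Conditions: t-BuPh2SiCl, imidazole, DMF, 0 °C → rt
Reagents that add atoms: tert-butyl(chloro)diphenylsilane, CC(C)(C)[Si](Cl)(c1ccccc1)c1ccccc1
Why: Imidazole-promoted silylation (substitution at silicon) of the only hydroxyl present; the bulky, acid-stable silyl ether is chosen to survive steps 2, 3 and 8 and to keep O7 capped to the end.

Step 2
Reactants: 2 tert-butyl[(2,5-dimethoxyphenyl)methoxy]diphenylsilane
Product: 3 2-{[tert-butyl(diphenyl)silyl]oxymethyl}cyclohexa-2,5-diene-1,4-dione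
Conditions: (NH4)2Ce(NO3)6 (2.5 equiv), MeCN/H2O (2:1), 0 °C, 20 min
Reagents that add atoms: water, O
Why: Oxidative demethylation of a para-dimethoxyarene by tetravalent cerium (two one-electron oxidations, addition of water at the ipso carbons, loss of two molecules of methanol); the robust silyl ether and the short contact time at 0 °C should keep the side chain intact.

Step 3
Reactants: 3 2-{[tert-butyl(diphenyl)silyl]oxymethyl}cyclohexa-2,5-diene-1,4-dione; 4 cyclopenta-1,3-diene (freshly distilled)
Product: 5 (1R,2S,7R,8S)-4-{[tert-butyl(diphenyl)silyl]oxymethyl}tricyclo[6.2.1.0(2,7)]undeca-4,9-diene-3,6-dione (endo adduct, cis ring fusion, ene-dione ring under the norbornene alkene)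
Conditions: (R)-tetrahydro-1-(2-methylphenyl)-3,3-diphenyl-1H,3H-pyrrolo[1,2-c][1,3,2]oxazaborole (20 mol %), Tf2NH (18 mol %), CH2Cl2, −78 °C; filtration through silica, no amine quench
Reagents that add atoms: none
Why: Enantioselective endo Diels–Alder reaction of a quinone under a protonated chiral oxazaborolidine: the diene adds to the unsubstituted, less hindered C2=C3 bond, and the endo transition state places the ene-dione ring under the new norbornene alkene. With the catalyst bound to the C4 carbonyl oxygen (lone pair syn to C3–H) and one face screened by its aryl group, cyclopentadiene is expected to bond to the Re face of C3 and the Si face of C2, which sets the two ring-fusion and two bridgehead centres in one step.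

Step 4
Reactants: 5 (1R,2S,7R,8S)-4-{[tert-butyl(diphenyl)silyl]oxymethyl}tricyclo[6.2.1.0(2,7)]undeca-4,9-diene-3,6-dione
Product: 7 (1R,2S,4S,5R,7R,8S)-4-{[tert-butyl(diphenyl)silyl]oxymethyl}-4,5-epoxytricyclo[6.2.1.0(2,7)]undec-9-ene-3,6-dione (oxirane oxygen on the convex face, cis to the ring-fusion hydrogens), via hydroperoxy enolate 6 (not isolated)
Conditions: 30% aq. H2O2 (3 equiv), Na2CO3 (0.5 equiv), acetone/H2O, 0 °C
Reagents that add atoms: hydrogen peroxide, OO
Why: The hydroperoxide anion, a soft alpha-effect nucleophile, adds in conjugate fashion to C5, the unsubstituted terminus of the ene-dione alkene (β to the C1 carbonyl), to give the C1/C6 enolate 6. The enolate carbon C6 then attacks the proximal peroxide oxygen and expels hydroxide, a 3-exo-tet closure that forms the C6–O bond and completes the oxirane; the closest known reaction type is the Weitz–Scheffer epoxidation of ene-diones, well established for cyclopentadiene–quinone adducts. Both new stereocentres are controlled by the scaffold: in the endo adduct the norbornene alkene covers the concave face of the ene-dione ring, so the peroxide bonds to C5 from the convex face (cis to the ring-fusion hydrogens), and because an oxirane on a six-membered ring must be cis-fused, C6 follows C5. The absolute configuration at C5 and C6 is thereby relayed from the ring-fusion centres set in step 3. Three selectivities are needed: chemoselectivity for C5=C6 over the norbornene alkene, secured by the nucleophilic nature of the oxidant, which ignores an unactivated alkene; facial selectivity, secured by the fold of the tricycle; and epoxidation outrunning base-induced enolisation toward the aromatic hydroquinone tautomer, secured by the weak carbonate base, the low temperature and the high nucleophilicity of hydroperoxide. The silyl ether is inert to carbonate and the oxirane formed is stable under the conditions.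

Step 5
Reactants: 7 (1R,2S,4S,5R,7R,8S)-4-{[tert-butyl(diphenyl)silyl]oxymethyl}-4,5-epoxytricyclo[6.2.1.0(2,7)]undec-9-ene-3,6-dione
Product: 8 (1R,2S,3S,4R,5S,6R,7R,8S)-4-{[tert-butyl(diphenyl)silyl]oxymethyl}-4,5-epoxytricyclo[6.2.1.0(2,7)]undec-9-ene-3,6-diol (both hydroxyls on the concave face, anti to the oxirane)
Conditions: NaBH4, CeCl3·7H2O, MeOH/CH2Cl2 (1:1), −40 → 0 °C
Reagents that add atoms: none
Why: Borohydride reduction under Luche conditions: hydride reaches each ketone from the convex face because the norbornene alkene shields the concave one, so both hydroxyls end on the concave face, trans to the ring-fusion hydrogens and anti to the oxirane, which sets C1 and C4 cis to each other. Cerium trichloride keeps the medium non-basic, so the α,β-epoxy ketones are reduced without epimerisation or oxirane opening.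

Step 6
Reactants: 8 (1R,2S,3S,4R,5S,6R,7R,8S)-4-{[tert-butyl(diphenyl)silyl]oxymethyl}-4,5-epoxytricyclo[6.2.1.0(2,7)]undec-9-ene-3,6-diol
Product: 9 (1S,4R,5S,6R)-6-{[tert-butyl(diphenyl)silyl]oxymethyl}-5,6-epoxycyclohex-2-ene-1,4-diol (hydroxyls cis to each other, both trans to the oxirane oxygen)
Conditions: Ph2O, 240 °C, 20 min, N2 stream
Reagents that add atoms: none
Why: Thermal retro-Diels–Alder reaction: the norbornene fragments into cyclopentadiene, which is swept out, and the cyclohexene, which regains C2=C3. None of C1, C4, C5 or C6 takes part, so their configurations are retained.

Step 7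
Reactants: 9 (1S,4R,5S,6R)-6-{[tert-butyl(diphenyl)silyl]oxymethyl}-5,6-epoxycyclohex-2-ene-1,4-diol
Product: 10 (1S,4R,5S,6R)-6-{[tert-butyl(diphenyl)silyl]oxymethyl}-5,6-epoxycyclohex-2-ene-1,4-diyl dibenzoate
Conditions: PhCOCl (3 equiv), 4-(dimethylamino)pyridine (cat.), pyridine, CH2Cl2, 0 °C → rt
Reagents that add atoms: benzoyl chloride, O=C(Cl)c1ccccc1
Why: Acyl transfer under nucleophilic catalysis; O1 and O4 are the only free hydroxyls, so no selectivity is required, and the mild base leaves the oxirane and the silyl ether untouched.

Step 8
Reactants: 10 (1S,4R,5S,6R)-6-{[tert-butyl(diphenyl)silyl]oxymethyl}-5,6-epoxycyclohex-2-ene-1,4-diyl dibenzoate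
Product: 12 (1S,4R,5S,6R)-6-{[tert-butyl(diphenyl)silyl]oxymethyl}-5,6-dihydroxycyclohex-2-ene-1,4-diyl dibenzoate, via dioxolanylium ion 11 (not isolated)
Conditions: HClO4 (70% aq., 0.3 equiv), THF/H2O (4:1), 0 °C → rt
Reagents that add atoms: water, O
Why: Acid-catalysed epoxide hydrolysis with anchimeric assistance: the protonated oxirane opens at the tertiary C6, where the carbonyl oxygen of the anti-disposed C1 benzoate attacks from the rear (5-exo) to give the cis-fused dioxolanylium ion 11, which water converts through its orthoacid into the C1 benzoate and a C6 hydroxyl; direct rear-side attack of water at C6 gives the same product. C6 is inverted (hydroxyl now cis to the C1 benzoate and trans to O5), C5 keeps its oxygen and configuration, and the silyl ether survives dilute acid, which keeps O7 out of any acyl transfer.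

Step 9
Reactants: 12 (1S,4R,5S,6R)-6-{[tert-butyl(diphenyl)silyl]oxymethyl}-5,6-dihydroxycyclohex-2-ene-1,4-diyl dibenzoate
Product: 13 (1S,4R,5S,6R)-5,6-dihydroxy-6-(hydroxymethyl)cyclohex-2-ene-1,4-diyl dibenzoate
Conditions: HF·pyridine, pyridine, THF, 0 °C → rt
Reagents that add atoms: none
Why: Fluoride-driven cleavage of the silyl ether (formation of the strong Si–F bond) under mildly acidic, non-basic conditions, chosen so that neither benzoate migrates to a neighbouring hydroxyl nor is cleaved; no stereocentre is touched.

## Compound list

1 | (2,5-dimethoxyphenyl)methanol | COc1ccc(OC)c(CO)c1 | starting material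
2 | tert-butyl[(2,5-dimethoxyphenyl)methoxy]diphenylsilane | COc1ccc(OC)c(CO[Si](c2ccccc2)(c2ccccc2)C(C)(C)C)c1 | intermediate
3 | 2-{[tert-butyl(diphenyl)silyl]oxymethyl}cyclohexa-2,5-diene-1,4-dione | O=C1C=CC(=O)C(CO[Si](c2ccccc2)(c2ccccc2)C(C)(C)C)=C1 | intermediate
4 | cyclopenta-1,3-diene | C1=CCC=C1 | starting material
5 | (1R,2S,7R,8S)-4-{[tert-butyl(diphenyl)silyl]oxymethyl}tricyclo[6.2.1.0(2,7)]undeca-4,9-diene-3,6-dione, endo adduct | O=C1C=C(CO[Si](c2ccccc2)(c2ccccc2)C(C)(C)C)C(=O)[C@H]2[C@H]3C=C[C@H](C3)[C@@H]12 | intermediate
6 | sodium enolate (C6=C1–O) of the C5 hydroperoxide, hydroperoxy group on the convex face | [Na+].O=C1[C@H](OO)C(CO[Si](c2ccccc2)(c2ccccc2)C(C)(C)C)=C([O-])[C@H]2[C@H]3C=C[C@H](C3)[C@@H]12 | intermediate (not isolated)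
7 | (1R,2S,4S,5R,7R,8S)-4-{[tert-butyl(diphenyl)silyl]oxymethyl}-4,5-epoxytricyclo[6.2.1.0(2,7)]undec-9-ene-3,6-dione, convex-face oxirane | O=C1[C@@H]2O[C@]2(CO[Si](c3ccccc3)(c3ccccc3)C(C)(C)C)C(=O)[C@H]3[C@H]4C=C[C@H](C4)[C@@H]13 | intermediate
8 | (1R,2S,3S,4R,5S,6R,7R,8S)-4-{[tert-butyl(diphenyl)silyl]oxymethyl}-4,5-epoxytricyclo[6.2.1.0(2,7)]undec-9-ene-3,6-diol, hydroxyls concave and anti to the oxirane | O[C@H]1[C@@H]2O[C@]2(CO[Si](c3ccccc3)(c3ccccc3)C(C)(C)C)[C@@H](O)[C@H]3[C@H]4C=C[C@H](C4)[C@@H]13 | intermediate
9 | (1S,4R,5S,6R)-6-{[tert-butyl(diphenyl)silyl]oxymethyl}-5,6-epoxycyclohex-2-ene-1,4-diol | O[C@H]1[C@@H]2O[C@]2(CO[Si](c3ccccc3)(c3ccccc3)C(C)(C)C)[C@@H](O)C=C1 | intermediate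
10 | (1S,4R,5S,6R)-6-{[tert-butyl(diphenyl)silyl]oxymethyl}-5,6-epoxycyclohex-2-ene-1,4-diyl dibenzoate | O=C(O[C@H]1[C@@H]2O[C@]2(CO[Si](c3ccccc3)(c3ccccc3)C(C)(C)C)[C@@H](OC(=O)c3ccccc3)C=C1)c1ccccc1 | intermediate
11 | 2-phenyl-1,3-dioxolan-2-ylium perchlorate cis-fused across O1–C1–C6–O6, C5 hydroxyl on the opposite face, C4 benzoate retained | O=C(O[C@H]1[C@H](O)[C@@]2(CO[Si](c3ccccc3)(c3ccccc3)C(C)(C)C)[O+]=C(c3ccccc3)O[C@H]2C=C1)c1ccccc1.[O-]Cl(=O)(=O)=O | intermediate (not isolated)
12 | (1S,4R,5S,6R)-6-{[tert-butyl(diphenyl)silyl]oxymethyl}-5,6-dihydroxycyclohex-2-ene-1,4-diyl dibenzoate | O=C(O[C@H]1C=C[C@@H](OC(=O)c2ccccc2)[C@H](O)[C@]1(O)CO[Si](c2ccccc2)(c2ccccc2)C(C)(C)C)c1ccccc1 | intermediate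
13 | (1S,4R,5S,6R)-5,6-dihydroxy-6-(hydroxymethyl)cyclohex-2-ene-1,4-diyl dibenzoate | O=C(O[C@H]1C=C[C@@H](OC(=O)c2ccccc2)[C@H](O)[C@]1(O)CO)c1ccccc1 | target

## Step count and least certain steps

Total steps: 9. Longest linear sequence: 9 steps (1 to 13; 4 enters in step 3).

**Step 4 (key step).** The most likely failure is base-induced enolisation of the cis-fused ene-dione and tautomerisation to the aromatic hydroquinone, which destroys the scaffold stereocentres. The risk is higher than for an unsubstituted adduct because conjugate addition to the trisubstituted alkene is slower. The fallback removes one carbonyl before the epoxidation; it sets out from 5 and rejoins the route at 8, at the cost of one extra step. Luche reduction (NaBH4 0.3 equiv, CeCl3·7H2O, MeOH, −78 °C) of the less hindered C4 carbonyl from the convex face would give the hydroxy enone F1, which cannot tautomerise to an arene. Alkaline hydrogen peroxide (or tert-butyl hydroperoxide with benzyltrimethylammonium hydroxide) would epoxidise the remaining enone of F1 from the convex face, forming the same C5–O and C6–O bonds, to give the epoxy ketol F2. NaBH4 reduction of its C1 ketone from the convex face would give 8.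

**Step 3.** The most likely failure is insufficient enantioselectivity. With a symmetric diene, catalyst binding at the C1 carbonyl instead of the C4 carbonyl leads to the antipodal adduct, and a silyloxymethyl group biases the two carbonyls only weakly; the uncatalysed addition of cyclopentadiene to quinones is also fast. The fallback separates antipodes after a racemic cycloaddition; it sets out from 3 and 4 and rejoins at 8, losing at least half of the material. Uncatalysed cycloaddition (CH2Cl2, 0 °C) would give the racemic endo adduct F3; steps 4 and 5 applied unchanged would give the racemic epoxy dione F4 and the racemic diol F5. Acylation of F5 with vinyl acetate catalysed by Burkholderia cepacia lipase in tert-butyl methyl ether, stopped near half conversion, is expected to esterify the less hindered C4 hydroxyl of one antipode only. Taking the case that the wanted antipode reacts, the C4 monoacetate F6 would be separated from the unreacted antipodal diol F7 and methanolysed (K2CO3, MeOH) to 8; if the enzyme preferred the other antipode, the unreacted alcohol fraction would be carried on instead.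

**Step 8.** The most likely failure is loss of regiocontrol in the oxirane opening, either by participation of the C4 benzoate at C5 (inversion at the wrong carbon) or by the benzoyl group coming to rest on the tertiary O6. Both esters stand anti to the oxirane, and the cationic character at C6 is damped by two β-oxygens. The fallback introduces the esters one after the other so that only the C1 ester can participate; it sets out from 9 and rejoins at 12, with two extra steps. Selective silylation of the less hindered C4 hydroxyl of 9 (Et3SiCl, imidazole, CH2Cl2, −40 °C) would give the C4 triethylsilyl ether F8, and benzoylation of the remaining C1 hydroxyl the monobenzoate F9. Dilute aqueous HClO4 in THF would then remove the labile triethylsilyl group and open the oxirane at C6 with only one ester available for assistance, giving the triol monobenzoate F10. The allylic C4 hydroxyl of F10, the only secondary hydroxyl not flanked by the quaternary carbon, would be benzoylated selectively (PhCOCl 1.1 equiv, pyridine, −30 °C) to 12.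

**Step 6.** The most likely failure is thermal decomposition of the free epoxy diol before cycloreversion is complete (attack of a neighbouring hydroxyl on the oxirane, dehydration toward an arene), since expulsion of cyclopentadiene needs well above 200 °C. The fallback changes the order of events and the phase; it sets out from 8 and rejoins at 10, with no extra step. Benzoylation of both concave hydroxyls on the scaffold (PhCOCl, 4-(dimethylamino)pyridine, pyridine, 50 °C) would give the tricyclic dibenzoate F11, which has no free hydroxyl. Flash vacuum pyrolysis (about 500 °C, 0.01 mbar, short contact time) would then release 10 directly.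

## Further compounds

F1 | step 4 | hydroxy enone: C4 carbinol (hydroxyl concave), C1 ketone, C5=C6 alkene, on the endo tricycle | O[C@H]1C=C(CO[Si](c2ccccc2)(c2ccccc2)C(C)(C)C)C(=O)[C@H]2[C@H]3C=C[C@H](C3)[C@@H]12
F2 | step 4 | epoxy ketol: convex-face C5–C6 oxirane, C4 carbinol (hydroxyl concave), C1 ketone | O[C@H]1[C@@H]2O[C@]2(CO[Si](c3ccccc3)(c3ccccc3)C(C)(C)C)C(=O)[C@H]3[C@H]4C=C[C@H](C4)[C@@H]13
F3 | step 3 | racemic endo adduct (racemate of 5, one antipode drawn) | O=C1C=C(CO[Si](c2ccccc2)(c2ccccc2)C(C)(C)C)C(=O)[C@H]2[C@H]3C=C[C@H](C3)[C@@H]12
F4 | step 3 | racemic convex-face epoxy dione (racemate of 7, one antipode drawn) | O=C1[C@@H]2O[C@]2(CO[Si](c3ccccc3)(c3ccccc3)C(C)(C)C)C(=O)[C@H]3[C@H]4C=C[C@H](C4)[C@@H]13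
F5 | step 3 | racemic tricyclic epoxy diol (racemate of 8, one antipode drawn) | O[C@H]1[C@@H]2O[C@]2(CO[Si](c3ccccc3)(c3ccccc3)C(C)(C)C)[C@@H](O)[C@H]3[C@H]4C=C[C@H](C4)[C@@H]13
F6 | step 3 | C4 monoacetate of 8 | CC(=O)O[C@H]1[C@@H]2O[C@]2(CO[Si](c3ccccc3)(c3ccccc3)C(C)(C)C)[C@@H](O)[C@H]3[C@H]4C=C[C@H](C4)[C@@H]13
F7 | step 3 | antipode of 8 (unreacted diol) | O[C@@H]1[C@H]2O[C@@]2(CO[Si](c3ccccc3)(c3ccccc3)C(C)(C)C)[C@H](O)[C@@H]3[C@@H]4C=C[C@@H](C4)[C@H]13
F8 | step 8 | C4 triethylsilyl ether of 9 | CC[Si](CC)(CC)O[C@H]1[C@@H]2O[C@]2(CO[Si](c3ccccc3)(c3ccccc3)C(C)(C)C)[C@@H](O)C=C1
F9 | step 8 | C1 benzoate, C4 triethylsilyl ether of 9 | CC[Si](CC)(CC)O[C@H]1[C@@H]2O[C@]2(CO[Si](c3ccccc3)(c3ccccc3)C(C)(C)C)[C@@H](OC(=O)c3ccccc3)C=C1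
F10 | step 8 | triol monobenzoate: C1 benzoate; C4, C5, C6 hydroxyls free; O7 silylated | O=C(O[C@H]1C=C[C@@H](O)[C@H](O)[C@]1(O)CO[Si](c2ccccc2)(c2ccccc2)C(C)(C)C)c1ccccc1
F11 | step 6 | dibenzoate of 8 on the tricyclic scaffold | O=C(O[C@H]1[C@@H]2O[C@]2(CO[Si](c3ccccc3)(c3ccccc3)C(C)(C)C)[C@@H](OC(=O)c3ccccc3)[C@H]3[C@H]4C=C[C@H](C4)[C@@H]13)c1ccccc1
A1 | alternative 1 | (1E,3E)-buta-1,3-diene-1,4-diyl diacetate | CC(=O)O/C=C/C=C/OC(C)=O
A2 | alternative 1 | (2E)-2,3-bis(chloroacetoxy)prop-2-enal | ClCC(=O)O/C=C(/OC(=O)CCl)C=O
A3 | alternative 1 | cycloadduct: C1/C4 acetates, C5/C6 chloroacetates, C7 aldehyde | CC(=O)O[C@H]1C=C[C@@H](OC(C)=O)[C@H](OC(=O)CCl)[C@]1(OC(=O)CCl)C=O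
A4 | alternative 2 | 5,6-trans-dioxygenated cyclohexa-1,3-diene, O5/O7 di-tert-butylsilylene, free C6 hydroxyl | C1=CC=C[C@H](O[Si](C(C)(C)C)(C(C)(C)C)OC2)[C@@]12O
A5 | alternative 2 | endoperoxide bridging C1 and C4 | O3[C@H]1C=C[C@@H](O3)[C@H](O[Si](C(C)(C)C)(C(C)(C)C)OC2)[C@@]12O
A6 | alternative 3 | (1S,2S)-3-bromocyclohexa-3,5-diene-1,2-diol | O[C@H]1C=CC=C(Br)[C@H]1O
A7 | alternative 3 | diene: C4 benzoate, C5 silyl ether, C6 silyloxymethyl, C6=C1–C2=C3 | O=C(O[C@@H]1C=CC=C(CO[Si](C)(C)C(C)(C)C)[C@H]1O[Si](C)(C)C(C)(C)C)c1ccccc1
A8 | alternative 3 | C1,C6-cis-diol from dihydroxylation of the diene | O=C(O[C@@H]1C=C[C@H](O)[C@@](O)(CO[Si](C)(C)C(C)(C)C)[C@H]1O[Si](C)(C)C(C)(C)C)c1ccccc1
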